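**Retrosynthetic overview**
1. Target 9 is the threo (1R,2R) benzylic acetate of an 8-O-4' neolignan. The cinnamyl alcohol arm is cut last at the aryl–vinyl bond (Stille), giving aryl bromide 7 and stannane 8, so the primary hydroxyl only appears after the acetate is in place.
2. 7 comes from acetylation of alcohol 6, which comes from Felkin–Anh reduction of the (R)-α-aryloxy ketone 5 (C1 is set from C2).
3. Key disconnection: the C2–O aryl ether bond of 5, made from racemic α-bromo ketone 3 and phenol 4 in an enantioconvergent etherification (new step, sets C2).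
4. 3 comes from ketone 2, which comes from acid chloride 1 and EtMgBr.
5. No ring is formed; both benzene rings are bought.

Assumption: which antipode of the chiral ammonium salt gives the (R)-ether in step 3 is fixed in a first small-scale run.

**Route**

Step 1
Reactants: 1 3,4,5-trimethoxybenzoyl chloride
Product: 2 1-(3,4,5-trimethoxyphenyl)propan-1-one
Conditions: EtMgBr (1.1 equiv), Fe(acac)3 (3 mol%), THF, −78 °C, 15 min; aq. NH4Cl
Reagents that add atoms: ethylmagnesium bromide (CC[Mg]Br)
Why: Iron-catalysed acylation of a Grignard reagent (Kumada-type cross-coupling of an acid chloride) is much faster than addition to the ketone formed, so it stops cleanly at the ketone.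

Step 2
Reactants: 2 1-(3,4,5-trimethoxyphenyl)propan-1-one
Product: 3 rac-2-bromo-1-(3,4,5-trimethoxyphenyl)propan-1-one
Conditions: CuBr2 (2.1 equiv), EtOAc/CHCl3 1:1, reflux
Reagents that add atoms: copper dibromide, CuBr2 ([Cu+2].[Br-].[Br-])
Why: CuBr2 α-bromination of an enolisable aryl ketone goes through the copper enolate and brominates only the α-carbon, not the electron-rich ring; the racemate is what step 3 needs.

Step 3
Reactants: 3 rac-2-bromo-1-(3,4,5-trimethoxyphenyl)propan-1-one; 4 4-bromo-2,6-dimethoxyphenol (1.2 equiv)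
Product: 5 (2R)-2-(4-bromo-2,6-dimethoxyphenoxy)-1-(3,4,5-trimethoxyphenyl)propan-1-one
Conditions: homochiral C2-symmetric N-spiro bis(binaphthyl-2,2'-dimethylene)ammonium bromide with 3,3'-bis(3,4,5-trifluorophenyl) groups (10 mol%, one enantiomer, whichever gives the (R)-ether), powdered K2CO3 (2 equiv), toluene, 0 °C, 48 h
Reagents that add atoms: none
Why: Proposed new method: enantioconvergent phase-transfer O-alkylation of a phenol by a racemic α-bromo ketone (a dynamic kinetic resolution). The chiral ammonium carries the phenoxide of 4 into toluene as a tight ion pair that also holds the carbonyl of 3 through its α-ammonium C–H bonds, so SN2 attack with inversion is fast only on (S)-3 and gives (R)-5. The bromide set free returns as the chiral ammonium bromide and racemises unreacted 3 by degenerate bromide–bromide SN2 exchange faster than the ether forms. The solid potassium phenoxide is insoluble in toluene, so there is no racemic background; the phenoxide is too weak a base to enolise 5; and the blocked ortho and para positions of 4 allow only O-alkylation. Closest known reaction type: chiral ammonium or hydrogen-bond-donor phase-transfer-catalysed enantioconvergent substitution of racemic α-bromo ketones by azide or fluoride, together with the racemic Williamson coupling of α-bromopropiophenones with 2,6-dimethoxyphenols.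

Step 4
Reactants: 5 (2R)-2-(4-bromo-2,6-dimethoxyphenoxy)-1-(3,4,5-trimethoxyphenyl)propan-1-one
Product: 6 (1R,2R)-2-(4-bromo-2,6-dimethoxyphenoxy)-1-(3,4,5-trimethoxyphenyl)propan-1-ol (threo)
Conditions: NaBH4, 15-crown-5, MeOH, −20 °C
Reagents that add atoms: none
Why: With sodium sequestered by the crown ether no chelate can form, so hydride adds by the polar Felkin–Anh model (aryloxy group anti to the incoming hydride) and gives the syn (threo) alcohol; C1 is set as R by 1,2-induction from C2, which is not epimerised at this temperature.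

Step 5
Reactants: 6 (1R,2R)-2-(4-bromo-2,6-dimethoxyphenoxy)-1-(3,4,5-trimethoxyphenyl)propan-1-ol
Product: 7 (1R,2R)-2-(4-bromo-2,6-dimethoxyphenoxy)-1-(3,4,5-trimethoxyphenyl)propyl acetate
Conditions: Ac2O, Et3N, DMAP (10 mol%), CH2Cl2, 0 °C to rt
Reagents that add atoms: acetic anhydride (CC(=O)OC(C)=O)
Why: DMAP-catalysed O-acylation forms the acyl–oxygen bond only, so C1 keeps its configuration, and the molecule has no other hydroxyl.

Step 6
Reactants: 7 (1R,2R)-2-(4-bromo-2,6-dimethoxyphenoxy)-1-(3,4,5-trimethoxyphenyl)propyl acetate; 8 (E)-3-(tributylstannyl)prop-2-en-1-ol (1.2 equiv)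
Product: 9 (1R,2R)-2-{4-[(E)-3-hydroxyprop-1-en-1-yl]-2,6-dimethoxyphenoxy}-1-(3,4,5-trimethoxyphenyl)propyl acetate (target)
Conditions: Pd(P(t-Bu)3)2 (3 mol%), CsF (2 equiv), 1,4-dioxane, 40 °C
Reagents that add atoms: none
Why: Stille cross-coupling with the electron-rich bulky phosphine on zerovalent palladium inserts into the unhindered, electron-rich aryl bromide and transfers the alkenyl group with retention of the E geometry; the near-neutral conditions leave the acetate, the free hydroxyl and both stereocentres untouched.

**Compound list**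
1 | 3,4,5-trimethoxybenzoyl chloride | COc1cc(C(Cl)=O)cc(OC)c1OC | starting material
2 | 1-(3,4,5-trimethoxyphenyl)propan-1-one | CCC(=O)c1cc(OC)c(OC)c(OC)c1 | intermediate
3 | rac-2-bromo-1-(3,4,5-trimethoxyphenyl)propan-1-one | CC(Br)C(=O)c1cc(OC)c(OC)c(OC)c1 | intermediate
4 | 4-bromo-2,6-dimethoxyphenol | COc1cc(Br)cc(OC)c1O | starting material
5 | (2R)-2-(4-bromo-2,6-dimethoxyphenoxy)-1-(3,4,5-trimethoxyphenyl)propan-1-one | COc1cc(C(=O)[C@@H](C)Oc2c(OC)cc(Br)cc2OC)cc(OC)c1OC | intermediate
6 | (1R,2R)-2-(4-bromo-2,6-dimethoxyphenoxy)-1-(3,4,5-trimethoxyphenyl)propan-1-ol | COc1cc([C@@H](O)[C@@H](C)Oc2c(OC)cc(Br)cc2OC)cc(OC)c1OC | intermediate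
7 | (1R,2R)-2-(4-bromo-2,6-dimethoxyphenoxy)-1-(3,4,5-trimethoxyphenyl)propyl acetate | COc1cc([C@@H](OC(C)=O)[C@@H](C)Oc2c(OC)cc(Br)cc2OC)cc(OC)c1OC | intermediate
8 | (E)-3-(tributylstannyl)prop-2-en-1-ol | CCCC[Sn](CCCC)(CCCC)/C=C/CO | starting material
9 | (1R,2R)-2-{4-[(E)-3-hydroxyprop-1-en-1-yl]-2,6-dimethoxyphenoxy}-1-(3,4,5-trimethoxyphenyl)propyl acetate | COc1cc([C@@H](OC(C)=O)[C@@H](C)Oc2c(OC)cc(/C=C/CO)cc2OC)cc(OC)c1OC | target

**Step count**
Total: 6 steps. Longest linear sequence: 6 steps (1 → 2 → 3 → 5 → 6 → 7 → 9); 4 and 8 are bought.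

**Three steps most likely to fail**

Step 3 (the new step). The risks are low enantiomeric excess, if bromide exchange does not outpace etherification or a racemic background path operates, and slow reaction of the hindered phenoxide at 0 °C. The fallback uses known chemistry; it sets out from 4 and comes back at 5, replacing steps 1 to 3. Mitsunobu etherification of 4 with ethyl (S)-lactate (PPh3, DIAD, THF, 0 °C to rt) goes with SN2 inversion and gives ethyl (2R)-2-(4-bromo-2,6-dimethoxyphenoxy)propanoate F1. Treatment with MeNH(OMe)·HCl and i-PrMgCl in THF at −20 °C turns it into (2R)-2-(4-bromo-2,6-dimethoxyphenoxy)-N-methoxy-N-methylpropanamide F2. Commercial 3,4,5-trimethoxyphenylmagnesium bromide in THF at −20 to 0 °C then adds once to the Weinreb amide, whose chelated tetrahedral intermediate prevents over-addition, and delivers 5.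

Step 4. The risk is an insufficient threo:erythro ratio if residual cation chelation by the 2,6-dimethoxyphenoxy group competes with the Felkin–Anh pathway. The fallback sets out from 5 and comes back at 7, so step 5 is not needed. Chelation-controlled reduction with Zn(BH4)2 in Et2O at −20 °C is used on purpose to give the erythro alcohol (1S,2R)-2-(4-bromo-2,6-dimethoxyphenoxy)-1-(3,4,5-trimethoxyphenyl)propan-1-ol F3. Mitsunobu esterification with acetic acid (PPh3, DIAD, AcOH, THF, 0 °C) then inverts C1 and gives the threo acetate 7 directly.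

Step 6. The risks are sluggish oxidative addition of the electron-rich bromide, protodestannylation, and fluoride-promoted acetyl transfer to the free primary hydroxyl. The fallback sets out from 7 and comes back at 9. Suzuki–Miyaura coupling of 7 with commercial (E)-tert-butyldimethylsilyl-protected 3-hydroxyprop-1-enylboronic acid pinacol ester (Pd(dppf)Cl2, K3PO4, dioxane/H2O, 60 °C) keeps the hydroxyl masked and gives (1R,2R)-2-{4-[(E)-3-(tert-butyldimethylsilyloxy)prop-1-en-1-yl]-2,6-dimethoxyphenoxy}-1-(3,4,5-trimethoxyphenyl)propyl acetate F4. HF·pyridine in THF at 0 °C removes the silyl group without touching the acetate and gives 9.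

**Further compounds**
F1 | step 3 | ethyl (2R)-2-(4-bromo-2,6-dimethoxyphenoxy)propanoate | CCOC(=O)[C@@H](C)Oc1c(OC)cc(Br)cc1OC
F2 | step 3 | (2R)-2-(4-bromo-2,6-dimethoxyphenoxy)-N-methoxy-N-methylpropanamide | CON(C)C(=O)[C@@H](C)Oc1c(OC)cc(Br)cc1OC
F3 | step 4 | (1S,2R)-2-(4-bromo-2,6-dimethoxyphenoxy)-1-(3,4,5-trimethoxyphenyl)propan-1-ol | COc1cc([C@H](O)[C@@H](C)Oc2c(OC)cc(Br)cc2OC)cc(OC)c1OC
F4 | step 6 | (1R,2R)-2-{4-[(E)-3-(tert-butyldimethylsilyloxy)prop-1-en-1-yl]-2,6-dimethoxyphenoxy}-1-(3,4,5-trimethoxyphenyl)propyl acetate | COc1cc([C@@H](OC(C)=O)[C@@H](C)Oc2c(OC)cc(/C=C/CO[Si](C)(C)C(C)(C)C)cc2OC)cc(OC)c1OC
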